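**Retrosynthetic overview**

1. Target 16 is traced back through aryl acetate methanolysis, styrene cross-metathesis and reductive removal of three sulfonyl groups to the 3-allyl-4-sulfonyl oxane 12. The oxane (O1, C2–C6; Cα is the carbinol carbon on C5) is the only ring and is formed in step 7.
2. Key disconnection: C4–C5 of the oxane together with the C3–allyl bond. 12 comes from the acyclic epoxy vinyl sulfone 8 and allyllithium by conjugate addition followed by 6-exo epoxide opening in one flask.
3. Enabling feature: C5 carries the exocyclic carbinol carbon Cα (ArCH–OH) and is joined through C6H2 to O1, so C6–C5–Cα(OH)Ar is a latent trans-2,3-epoxy-3-arylpropyl ether. C4 is a bare CH2 next to the side-chain carbon C3, so C4/C3 can be the α/β carbons of a vinyl sulfone, and O1 tethers the two halves so that C4→C5 attack is 6-exo.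
4. 8 comes from cross-metathesis of the branched allylic ether 6 with phenyl vinyl sulfone. 6 comes from an Ir-catalysed asymmetric allylic etherification (sets C2) of epoxy alcohol 4 (asymmetric epoxidation; sets C5 and Cα) with carbonate 5; both halves derive from one cinnamyl alcohol 3.
5. Stereochemistry: C5/Cα by catalytic epoxidation, C2 by Ir catalysis, C3 relayed from C2 inside the key step; the C4 sulfone is a temporary activating group.

Key step: step 7

Remark: oxane numbering as above is used throughout. In step 5 the (Ra,R,R)-phosphoramidite is assumed to be the ligand antipode that gives the (R)-branched ether with O-nucleophiles; if the sense is opposite, the enantiomeric ligand is used. C4 of 12 is expected as a mixture and is erased in step 8.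

**Step 1**
Reactants: 1 methyl (E)-3-(4-hydroxyphenyl)prop-2-enoate
Product: 2 methyl (E)-3-[4-(tosyloxy)phenyl]prop-2-enoate
Conditions: TsCl, Et3N, DMAP (cat.), CH2Cl2, 0 °C → rt
Reagents that add atoms: p-toluenesulfonyl chloride, Cc1ccc(cc1)S(Cl)(=O)=O
Why: Phenol sulfonylation; the electron-poor tosyloxyaryl group later keeps the aryl epoxide and the benzylic ether from ionising and is removed reductively in step 8.

**Step 2**
Reactants: 2 methyl (E)-3-[4-(tosyloxy)phenyl]prop-2-enoate
Product: 3 4-[(E)-3-hydroxyprop-1-enyl]phenyl 4-methylbenzenesulfonate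
Conditions: DIBAL-H (2.2 equiv), CH2Cl2, –78 °C; Rochelle salt work-up
Reagents that add atoms: none
Why: DIBAL-H 1,2-reduction of an enoate to the allylic alcohol should leave the E-alkene and the aryl sulfonate untouched at –78 °C.

**Step 3**
Reactants: 3 4-[(E)-3-hydroxyprop-1-enyl]phenyl 4-methylbenzenesulfonate
Product: 4 4-[(2S,3S)-3-(hydroxymethyl)oxiran-2-yl]phenyl 4-methylbenzenesulfonate
Conditions: Ti(Oi-Pr)4 (10 mol%), L-(+)-diethyl tartrate (12 mol%), t-BuOOH, 4 Å MS, CH2Cl2, –20 °C
Reagents that add atoms: tert-butyl hydroperoxide, CC(C)(C)OO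
Why: Sharpless–Katsuki asymmetric epoxidation of an (E)-allylic alcohol; L-(+)-tartrate should deliver oxygen to the face that gives the (2S,3S)-epoxide, which fixes Cα as in the target and C5 in the configuration that is inverted in step 7.

**Step 4**
Reactants: 3 4-[(E)-3-hydroxyprop-1-enyl]phenyl 4-methylbenzenesulfonate
Product: 5 tert-butyl (E)-3-[4-(tosyloxy)phenyl]prop-2-enyl carbonate
Conditions: Boc2O (1.5 equiv), DMAP (cat.), CH2Cl2, 0 °C → rt
Reagents that add atoms: di-tert-butyl dicarbonate, CC(C)(C)OC(=O)OC(=O)OC(C)(C)C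
Why: O-acylation of the primary allylic alcohol gives an allylic carbonate whose leaving group (CO2 and tert-butoxide) is a poor competing nucleophile in step 5.

**Step 5**
Reactants: 4 4-[(2S,3S)-3-(hydroxymethyl)oxiran-2-yl]phenyl 4-methylbenzenesulfonate; 5 tert-butyl (E)-3-[4-(tosyloxy)phenyl]prop-2-enyl carbonate
Product: 6 4-[(1R)-1-{[(2S,3S)-3-(4-tosyloxyphenyl)oxiran-2-yl]methoxy}prop-2-enyl]phenyl 4-methylbenzenesulfonate
Conditions: 4, n-BuLi (1.0 equiv) then CuI (1.0 equiv), THF, –78 → 0 °C; 5 (1.2 equiv), [Ir(cod)Cl]2 (2 mol%), (Ra,R,R)-BINOL N,N-bis(1-phenylethyl)phosphoramidite (4 mol%), THF, rt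
Reagents that add atoms: none
Why: Iridium-catalysed asymmetric allylic etherification with a copper(I) alkoxide should attack the Ir-allyl complex at the aryl-bearing terminus (branched product), the chiral catalyst setting C2 as (R), while the soft, cold copper alkoxide should suppress Payne rearrangement of the epoxy alkoxide.

**Step 6**
Reactants: 6 4-[(1R)-1-{[(2S,3S)-3-(4-tosyloxyphenyl)oxiran-2-yl]methoxy}prop-2-enyl]phenyl 4-methylbenzenesulfonate; 7 phenyl vinyl sulfone
Product: 8 4-[(1R,2E)-3-(phenylsulfonyl)-1-{[(2S,3S)-3-(4-tosyloxyphenyl)oxiran-2-yl]methoxy}prop-2-enyl]phenyl 4-methylbenzenesulfonate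
Conditions: 7 (3 equiv), Hoveyda–Grubbs II (5–10 mol%), CH2Cl2, 40 °C
Reagents that add atoms: none
Why: Olefin cross-metathesis of the only alkene in 6 with phenyl vinyl sulfone, which does not homodimerise, should give the (E)-vinyl sulfone; epoxide and sulfonates are inert to the Ru carbene.

**Step 7**
Reactants: 8 4-[(1R,2E)-3-(phenylsulfonyl)-1-{[(2S,3S)-3-(4-tosyloxyphenyl)oxiran-2-yl]methoxy}prop-2-enyl]phenyl 4-methylbenzenesulfonate; 9 allyltributylstannane
Product: 12 4-[(2R,3R,5R)-5-[(R)-hydroxy(4-tosyloxyphenyl)methyl]-4-(phenylsulfonyl)-3-(prop-2-enyl)oxan-2-yl]phenyl 4-methylbenzenesulfonate (mixture at C4), via allyllithium 10 (not isolated), via lithiated sulfone 11 (not isolated)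
Conditions: 9 (1.2 equiv), n-BuLi (1.2 equiv), THF, –78 °C; then 8 in THF–toluene, –78 °C; then –78 → 0 °C; aq. NH4Cl
Reagents that add atoms: none
Why: Allyllithium adds to the β-carbon C3 of the γ-alkoxy vinyl sulfone (heteroconjugate addition) and the α-sulfonyl carbanion 11 then attacks the nearer epoxide carbon C5 in an intramolecular SN2 alkylation, a Michael-initiated ring closure that joins two established reaction types (organolithium addition to γ-oxygenated vinyl sulfones and epoxy sulfone cyclisation). The oxane closes by C4–C5 bond formation in the 6-exo-tet mode, the breaking epoxide C–O bond lying outside the new ring. C3 is set by 1,2-induction from C2: lithium is held by the C2 ether oxygen in the conformer with C2–H eclipsing the double bond, and the allyl group is delivered to the face of C3 syn to that oxygen, which is the 2,3-cis relationship of the target; C5 is set by inversion at the epoxide carbon and Cα is carried over unchanged from step 3, so their relationship is stereospecific; C4 forms as a mixture and is erased in step 8. The step needs addition to the vinyl sulfone before any attack on epoxide or sulfonate, which the much higher electrophilicity of the vinyl sulfone at –78 °C should secure, and exo rather than 7-endo benzylic opening, which the collinear geometry of the six-membered transition state and the electron-poor tosyloxyphenyl group should secure. The product chair places the C3 and C5 substituents equatorial and the C2 aryl group axial, a cost the irreversible intramolecular alkylation can bear.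

**Step 8**
Reactants: 12 4-[(2R,3R,5R)-5-[(R)-hydroxy(4-tosyloxyphenyl)methyl]-4-(phenylsulfonyl)-3-(prop-2-enyl)oxan-2-yl]phenyl 4-methylbenzenesulfonate
Product: 13 4-[(2R,3S,5R)-5-[(R)-hydroxy(4-hydroxyphenyl)methyl]-3-(prop-2-enyl)oxan-2-yl]phenol
Conditions: Mg turnings (excess), MeOH, rt (sonication)
Reagents that add atoms: none
Why: Magnesium in methanol (single-electron reductive desulfonylation) should cleave the C4–SO2Ph bond and both aryl O–SO2 bonds in one operation, removing the C4 stereocentre; no β-leaving group flanks C4, and at rt the terminal alkene and benzylic C–O bonds are not reduced and quinone-methide epimerisation at C2 is avoided.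

**Step 9**
Reactants: 13 4-[(2R,3S,5R)-5-[(R)-hydroxy(4-hydroxyphenyl)methyl]-3-(prop-2-enyl)oxan-2-yl]phenol; 14 4-ethenylphenyl acetate
Product: 15 4-[(E)-3-[(2R,3S,5R)-5-[(R)-hydroxy(4-hydroxyphenyl)methyl]-2-(4-hydroxyphenyl)oxan-3-yl]prop-1-enyl]phenyl acetate
Conditions: 14 (3–5 equiv), Hoveyda–Grubbs II (5 mol%), CH2Cl2, 40 °C
Reagents that add atoms: none
Why: Cross-metathesis of the terminal allyl group with a styrene should give the thermodynamically favoured (E)-aryl alkene; free phenols and the secondary alcohol are tolerated by the Ru catalyst.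

**Step 10**
Reactants: 15 4-[(E)-3-[(2R,3S,5R)-5-[(R)-hydroxy(4-hydroxyphenyl)methyl]-2-(4-hydroxyphenyl)oxan-3-yl]prop-1-enyl]phenyl acetate
Product: 16 4-[(2R,3S,5R)-5-[(R)-hydroxy(4-hydroxyphenyl)methyl]-3-[(E)-3-(4-hydroxyphenyl)prop-2-enyl]oxan-2-yl]phenol
Conditions: K2CO3 (cat.), MeOH, 0 °C → rt
Reagents that add atoms: none
Why: Base-catalysed methanolysis (transesterification) of the aryl acetate should free the third phenol under conditions mild enough to spare the p-hydroxybenzylic ether and alcohol.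

**Compound list**

1 | methyl (E)-3-(4-hydroxyphenyl)prop-2-enoate (methyl p-coumarate) | COC(=O)/C=C/c1ccc(O)cc1 | starting material
2 | methyl (E)-3-[4-(tosyloxy)phenyl]prop-2-enoate | COC(=O)/C=C/c1ccc(OS(=O)(=O)c2ccc(C)cc2)cc1 | intermediate
3 | 4-[(E)-3-hydroxyprop-1-enyl]phenyl 4-methylbenzenesulfonate | OC/C=C/c1ccc(OS(=O)(=O)c2ccc(C)cc2)cc1 | intermediate
4 | 4-[(2S,3S)-3-(hydroxymethyl)oxiran-2-yl]phenyl 4-methylbenzenesulfonate | OC[C@@H]1O[C@H]1c1ccc(OS(=O)(=O)c2ccc(C)cc2)cc1 | intermediate
5 | tert-butyl (E)-3-[4-(tosyloxy)phenyl]prop-2-enyl carbonate | CC(C)(C)OC(=O)OC/C=C/c1ccc(OS(=O)(=O)c2ccc(C)cc2)cc1 | intermediate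
6 | 4-[(1R)-1-{[(2S,3S)-3-(4-tosyloxyphenyl)oxiran-2-yl]methoxy}prop-2-enyl]phenyl 4-methylbenzenesulfonate | C=C[C@@H](OC[C@@H]1O[C@H]1c1ccc(OS(=O)(=O)c2ccc(C)cc2)cc1)c1ccc(OS(=O)(=O)c2ccc(C)cc2)cc1 | intermediate
7 | phenyl vinyl sulfone | C=CS(=O)(=O)c1ccccc1 | starting material
8 | 4-[(1R,2E)-3-(phenylsulfonyl)-1-{[(2S,3S)-3-(4-tosyloxyphenyl)oxiran-2-yl]methoxy}prop-2-enyl]phenyl 4-methylbenzenesulfonate | O=S(=O)(/C=C/[C@@H](OC[C@@H]1O[C@H]1c1ccc(OS(=O)(=O)c2ccc(C)cc2)cc1)c1ccc(OS(=O)(=O)c2ccc(C)cc2)cc1)c1ccccc1 | intermediate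
9 | allyltributylstannane | C=CC[Sn](CCCC)(CCCC)CCCC | starting material
10 | allyllithium | [Li]CC=C | intermediate (not isolated)
11 | lithium salt of the α-sulfonyl carbanion of 4-[(1R,2R)-2-[(phenylsulfonyl)methyl]-1-{[(2S,3S)-3-(4-tosyloxyphenyl)oxiran-2-yl]methoxy}pent-4-enyl]phenyl 4-methylbenzenesulfonate | [Li+].C=CC[C@@H]([CH-]S(=O)(=O)c1ccccc1)[C@@H](OC[C@@H]1O[C@H]1c1ccc(OS(=O)(=O)c2ccc(C)cc2)cc1)c1ccc(OS(=O)(=O)c2ccc(C)cc2)cc1 | intermediate (not isolated)
12 | 4-[(2R,3R,5R)-5-[(R)-hydroxy(4-tosyloxyphenyl)methyl]-4-(phenylsulfonyl)-3-(prop-2-enyl)oxan-2-yl]phenyl 4-methylbenzenesulfonate (C4 not defined) | C=CC[C@H]1C(S(=O)(=O)c2ccccc2)[C@@H]([C@@H](O)c2ccc(OS(=O)(=O)c3ccc(C)cc3)cc2)CO[C@H]1c1ccc(OS(=O)(=O)c2ccc(C)cc2)cc1 | intermediate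
13 | 4-[(2R,3S,5R)-5-[(R)-hydroxy(4-hydroxyphenyl)methyl]-3-(prop-2-enyl)oxan-2-yl]phenol | C=CC[C@H]1C[C@@H]([C@@H](O)c2ccc(O)cc2)CO[C@H]1c1ccc(O)cc1 | intermediate
14 | 4-ethenylphenyl acetate (4-acetoxystyrene) | CC(=O)Oc1ccc(C=C)cc1 | starting material
15 | 4-[(E)-3-[(2R,3S,5R)-5-[(R)-hydroxy(4-hydroxyphenyl)methyl]-2-(4-hydroxyphenyl)oxan-3-yl]prop-1-enyl]phenyl acetate | CC(=O)Oc1ccc(/C=C/C[C@H]2C[C@@H]([C@@H](O)c3ccc(O)cc3)CO[C@H]2c2ccc(O)cc2)cc1 | intermediate
16 | 4-[(2R,3S,5R)-5-[(R)-hydroxy(4-hydroxyphenyl)methyl]-3-[(E)-3-(4-hydroxyphenyl)prop-2-enyl]oxan-2-yl]phenol | Oc1ccc(/C=C/C[C@H]2C[C@@H]([C@@H](O)c3ccc(O)cc3)CO[C@H]2c2ccc(O)cc2)cc1 | target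

**Count and risks**

Total step count: 10. Longest linear sequence: 9 steps (1, 2, 3, 5, 6, 7, 8, 9, 10; step 4 is a one-step side branch from 3).

The three steps most likely to fail:

**Step 7.** What may go wrong: loss of facial control in the conjugate addition (open, non-chelated attack leading into the 2,3-trans series), competing deprotonation of the doubly activated C2–H with erosion of C2, or attack of the allyl reagent on a sulfonate or on the epoxide. The fallback buys the C2/C3 pair from auxiliary control and runs the same ring closure as a separate step. It sets out from compound 4 and comes back at compound 12.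
- (R)-4-Benzyl-2-oxazolidinone is N-acylated (n-BuLi, pent-4-enoyl chloride, THF, –78 °C) to (R)-4-benzyl-3-(pent-4-enoyl)oxazolidin-2-one F1.
- Its Z-boron enolate (Bu2BOTf, i-Pr2NEt, CH2Cl2, –78 → 0 °C) adds to commercial 4-formylphenyl 4-methylbenzenesulfonate in an Evans syn-aldol reaction to give the (2R,3R)-aldol adduct F2.
- LiBH4 (THF, MeOH, 0 °C) releases the auxiliary and should give the 1,3-diol F3.
- The primary hydroxyl is converted selectively into the phenyl sulfide F4 (PhSSPh, Bu3P, THF).
- Oxidation with H2O2 and ammonium molybdate in EtOH, which spares the terminal alkene, gives the hydroxy sulfone F5.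
- Epoxy alcohol 4 is converted into the epoxy triflate F6 (Tf2O, 2,6-lutidine, CH2Cl2, –78 °C).
- F6 alkylates the sodium alkoxide of F5 (NaH, THF, –40 → 0 °C) to give the epoxy sulfone F7.
- LiHMDS (THF, –78 → 0 °C) then generates the same carbanion 11, and the 6-exo epoxide opening should give 12.

**Step 5.** What may go wrong: Payne rearrangement or self-condensation of the epoxy alkoxide, or sluggish attack of the functionalised copper alkoxide on the Ir-allyl complex. The fallback takes the epoxide stereocentres from a ketone-catalysed epoxidation after the ether is made. It sets out from compound 3 (with 5) and comes back at compound 6.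
- The copper alkoxide of 3 is used as the O-nucleophile in the same Ir-catalysed etherification of 5 to give the bis-allylic ether F8.
- Shi asymmetric epoxidation with the enantiomeric (L-fructose-derived) ketone, Oxone and K2CO3 at 0 °C should then epoxidise the trans-disubstituted styrenyl alkene to the (S,S)-epoxide much faster than the terminal vinyl group, giving 6.

**Step 6.** What may go wrong: slow cross-metathesis at the branched, oxygenated allylic position with catalyst decomposition. The fallback replaces metathesis with radical addition and elimination. It sets out from compound 6 and comes back at compound 8.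
- Radical selenosulfonation (PhSeSO2Ph, AIBN, benzene, 80 °C) places the sulfonyl group on the terminal carbon and gives the β-phenylseleno sulfone F9.
- Oxidation with H2O2 (THF, 0 °C → rt) and selenoxide syn-elimination, which avoids the oxygen-bearing C2, should give the (E)-vinyl sulfone 8.

**Further compounds**

F1 | step 7 | (R)-4-benzyl-3-(pent-4-enoyl)oxazolidin-2-one | C=CCCC(=O)N1[C@H](Cc2ccccc2)COC1=O
F2 | step 7 | 4-[(1R,2R)-2-{[(4R)-4-benzyl-2-oxooxazolidin-3-yl]carbonyl}-1-hydroxypent-4-enyl]phenyl 4-methylbenzenesulfonate | C=CC[C@@H](C(=O)N1[C@H](Cc2ccccc2)COC1=O)[C@@H](O)c1ccc(OS(=O)(=O)c2ccc(C)cc2)cc1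
F3 | step 7 | 4-[(1R,2S)-1-hydroxy-2-(hydroxymethyl)pent-4-enyl]phenyl 4-methylbenzenesulfonate | C=CC[C@@H](CO)[C@@H](O)c1ccc(OS(=O)(=O)c2ccc(C)cc2)cc1
F4 | step 7 | 4-[(1R,2R)-1-hydroxy-2-[(phenylsulfanyl)methyl]pent-4-enyl]phenyl 4-methylbenzenesulfonate | C=CC[C@@H](CSc1ccccc1)[C@@H](O)c1ccc(OS(=O)(=O)c2ccc(C)cc2)cc1
F5 | step 7 | 4-[(1R,2R)-1-hydroxy-2-[(phenylsulfonyl)methyl]pent-4-enyl]phenyl 4-methylbenzenesulfonate | C=CC[C@@H](CS(=O)(=O)c1ccccc1)[C@@H](O)c1ccc(OS(=O)(=O)c2ccc(C)cc2)cc1
F6 | step 7 | [(2S,3S)-3-(4-tosyloxyphenyl)oxiran-2-yl]methyl trifluoromethanesulfonate | FC(F)(F)S(=O)(=O)OC[C@@H]1O[C@H]1c1ccc(OS(=O)(=O)c2ccc(C)cc2)cc1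
F7 | step 7 | 4-[(1R,2R)-2-[(phenylsulfonyl)methyl]-1-{[(2S,3S)-3-(4-tosyloxyphenyl)oxiran-2-yl]methoxy}pent-4-enyl]phenyl 4-methylbenzenesulfonate | C=CC[C@@H](CS(=O)(=O)c1ccccc1)[C@@H](OC[C@@H]1O[C@H]1c1ccc(OS(=O)(=O)c2ccc(C)cc2)cc1)c1ccc(OS(=O)(=O)c2ccc(C)cc2)cc1
F8 | step 5 | 4-[(1R)-1-{[(E)-3-(4-tosyloxyphenyl)prop-2-enyl]oxy}prop-2-enyl]phenyl 4-methylbenzenesulfonate | C=C[C@@H](OC/C=C/c1ccc(OS(=O)(=O)c2ccc(C)cc2)cc1)c1ccc(OS(=O)(=O)c2ccc(C)cc2)cc1
F9 | step 6 | 4-[(1S)-3-(phenylsulfonyl)-2-(phenylselanyl)-1-{[(2S,3S)-3-(4-tosyloxyphenyl)oxiran-2-yl]methoxy}propyl]phenyl 4-methylbenzenesulfonate (selenium-bearing carbon not defined; benzylic centre spatially as in 6) | O=S(=O)(CC([Se]c1ccccc1)[C@@H](OC[C@@H]1O[C@H]1c1ccc(OS(=O)(=O)c2ccc(C)cc2)cc1)c1ccc(OS(=O)(=O)c2ccc(C)cc2)cc1)c1ccccc1
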